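**Plan**
- Cuts, in retrosynthetic order: the four O-benzyl groups; then ring C of the isoflavan at C2–C3 and C4–C4a (retro-[4+2]) to an O-aryl oxocarbenium ion and an (E)-stilbene; then the stilbene at the C6(flavanone)–vinyl bond to a 6-iodoflavanone and an (E)-styrylboronate.
- Enabling feature: C2 is a formaldehyde-level carbon on the phenolic O1, so ArO–CH2(+) is a cationic 2-oxadiene (C2=O1(+)–C8a=C4a). The C3=C4 alkene carries at C4 the phloroglucinol-type ring A of the flavanone (O5, O7, O1 donors), which fixes where the cation develops.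
- Forward order: the flavanone ring system is bought as (2S)-naringenin; three fragments are made in 2 + 2 + 1 steps; Suzuki–Miyaura coupling gives the stilbene; the cationic [4+2] closes the chroman ring and unites all three aryl units; hydrogenolysis ends the route.
- Stereochemistry: flavanone C2 comes from (2S)-naringenin; the trans C3/C4 relation from the E alkene; the absolute 3R,4S sense from the chiral counter-anion of the acid catalyst.

Key step: step 7

Remark: (2S)-naringenin and 3-hydroxy-2,4-dimethoxybenzaldehyde are taken as commercial; the antipode of the chiral acid that favours the 3R,4S adduct has to be found by screening, and "the chiral acid" below means that antipode.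

**Step 1**
Reactants: 1 (2S)-naringenin
Product: 2 (2S)-7-(benzyloxy)-2-[4-(benzyloxy)phenyl]-5-hydroxychroman-4-one
Conditions: BnOH (2.2 equiv), PPh3, DIAD, THF, 0 °C to rt
Reagents that add atoms: benzyl alcohol (OCc1ccccc1)
Why: Mitsunobu O-alkylation should take the two acidic, unhindered phenols (O7, O4') and leave the 5-OH, which is hydrogen-bonded to the C4 carbonyl; the neutral medium avoids base-induced retro-oxa-Michael opening, so C2 should keep its S configuration.

**Step 2**
Reactants: 2 (2S)-7-(benzyloxy)-2-[4-(benzyloxy)phenyl]-5-hydroxychroman-4-one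
Product: 3 (2S)-7-(benzyloxy)-2-[4-(benzyloxy)phenyl]-5-hydroxy-6-iodochroman-4-one
Conditions: benzyltrimethylammonium dichloroiodate (1.05 equiv), CaCO3, CH2Cl2/MeOH, rt
Reagents that add atoms: benzyltrimethylammonium dichloroiodate (C[N+](C)(C)Cc1ccccc1.Cl[I-]Cl)
Why: Electrophilic aromatic iodination with this mild reagent is expected ortho to the free, chelated 5-OH, that is at C6 (the pattern known for 5-hydroxy-7-alkoxyflavones), while ring B with its single alkoxy donor is much less activated.

**Step 3**
Reactants: 4 3-hydroxy-2,4-dimethoxybenzaldehyde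
Product: 5 3-(benzyloxy)-2,4-dimethoxybenzaldehyde
Conditions: BnBr, K2CO3, DMF, rt
Reagents that add atoms: benzyl bromide (BrCc1ccccc1)
Why: Williamson ether synthesis on a phenoxide; the aldehyde is inert to carbonate at room temperature.

**Step 4**
Reactants: 5 3-(benzyloxy)-2,4-dimethoxybenzaldehyde
Product: 6 (E)-2-[2-(3-benzyloxy-2,4-dimethoxyphenyl)ethenyl]-4,4,5,5-tetramethyl-1,3,2-dioxaborolane
Conditions: bis(pinacolato)borylmethane, lithium 2,2,6,6-tetramethylpiperidide (LiTMP), THF, 0 °C, then 5 at −78 °C to rt
Reagents that add atoms: bis(pinacolato)borylmethane (CC1(C)OB(CB2OC(C)(C)C(C)(C)O2)OC1(C)C)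
Why: Boron-Wittig olefination: the α-boryl carbanion adds to the aldehyde and syn-elimination of the boron–oxygen unit should give the E vinylboronate.

**Step 5**
Reactants: 7 3-(benzyloxy)phenol
Product: 8 [3-(benzyloxy)phenoxy]methyl pivalate
Conditions: chloromethyl pivalate, Cs2CO3, DMF, rt
Reagents that add atoms: chloromethyl pivalate (CC(C)(C)C(=O)OCCl)
Why: SN2 O-alkylation of the caesium phenoxide at the activated chloromethyl carbon (Williamson type); the hindered pivaloyl carbonyl disfavours acyl transfer to the phenoxide.

**Step 6**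
Reactants: 3 (2S)-7-(benzyloxy)-2-[4-(benzyloxy)phenyl]-5-hydroxy-6-iodochroman-4-one; 6 (E)-2-[2-(3-benzyloxy-2,4-dimethoxyphenyl)ethenyl]-4,4,5,5-tetramethyl-1,3,2-dioxaborolane
Product: 9 (2S)-7-(benzyloxy)-2-[4-(benzyloxy)phenyl]-6-[(E)-2-(3-benzyloxy-2,4-dimethoxyphenyl)ethenyl]-5-hydroxychroman-4-one
Conditions: Pd(OAc)2 (5 mol %), SPhos (2-dicyclohexylphosphino-2',6'-dimethoxybiphenyl, 10 mol %), K3PO4, THF/H2O (10:1), 45 °C
Reagents that add atoms: none
Why: Suzuki–Miyaura coupling with a dialkylbiarylphosphine ligand suited to the doubly ortho-substituted, electron-rich iodide; the alkene geometry is retained, and phosphate at 45 °C is chosen to limit opening of the flavanone ring.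

**Step 7**
Reactants: 9 (2S)-7-(benzyloxy)-2-[4-(benzyloxy)phenyl]-6-[(E)-2-(3-benzyloxy-2,4-dimethoxyphenyl)ethenyl]-5-hydroxychroman-4-one; 8 [3-(benzyloxy)phenoxy]methyl pivalate
Product: 12 (2S)-7-(benzyloxy)-2-[4-(benzyloxy)phenyl]-6-[(3R,4S)-7-(benzyloxy)-3-(3-benzyloxy-2,4-dimethoxyphenyl)chroman-4-yl]-5-hydroxychroman-4-one, via aryloxymethyl oxocarbenium ion 10 (not isolated), via C4 benzylic cation 11 (not isolated)
Conditions: chiral confined imidodiphosphorimidate Brønsted acid (two 3,3'-bis[3,5-bis(trifluoromethyl)phenyl]-1,1'-bi-2-naphthol units on a P–N–P core with two N-triflyl groups, 5 mol %), 8 (1.5 equiv, slow addition), CH2Cl2, 4 Å MS, −40 °C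
Reagents that add atoms: none
Why: Proposed new method: the confined chiral acid should ionise the acylal 8 (loss of pivalic acid) to the O-aryl oxocarbenium ion 10, a cationic 2-oxadiene (C2=O1(+)–C8a=C4a) held as a contact ion pair by the chiral anion; its CH2 carbon should attack the alkene carbon of 9 that bears the dimethoxyaryl group, so that the charge arrives at C4 next to ring A of the flavanone (cation 11, an ortho/para-quinone-methide-type ion stabilised by O5, O7 and O1), which the resorcinol ring then captures. The closest known reaction types are the Lewis-acid-promoted oxa-Povarov reaction of aryl oxocarbenium ions with styrenes, the chiral-acid-catalysed aza-Povarov reaction and the asymmetric Prins-type addition of formaldehyde-derived oxocarbenium ions to styrenes under confined-acid catalysis; new is the catalytic, enantiofacially controlled oxa variant with a CH2 oxocarbenium ion on a stilbene. The chroman ring closes as a formal inverse-electron-demand [4+2] cycloaddition, in the stepwise limit a six-membered intramolecular Friedel–Crafts alkylation by the arene carbon ortho to O1 and para to the benzyloxy group. C3 is set when the chiral anion selects the alkene face (catalyst control, as the flavanone C2 centre is too remote to bias it), and C4 follows from C3: suprafacial transfer of the E geometry, or in the stepwise limit a chair-like closure with both aryl groups pseudo-equatorial, gives the trans (3R,4S) adduct. The step needs regioselectivity in the first C–C bond (secured by three conjugating oxygen donors on ring A, including the free 5-OH, against two on the other aryl group, whose 2-methoxy group is twisted out of plane), reaction at the alkene in preference to the arene positions (the push-substituted stilbene is the best π-nucleophile present, and 8 is added slowly to suppress its self-condensation) and closure para to the benzyloxy group instead of between the two oxygens (sterics).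

**Step 8**
Reactants: 12 (2S)-7-(benzyloxy)-2-[4-(benzyloxy)phenyl]-6-[(3R,4S)-7-(benzyloxy)-3-(3-benzyloxy-2,4-dimethoxyphenyl)chroman-4-yl]-5-hydroxychroman-4-one
Product: 13 (2S)-5,7-dihydroxy-6-[(3R,4S)-7-hydroxy-3-(3-hydroxy-2,4-dimethoxyphenyl)chroman-4-yl]-2-(4-hydroxyphenyl)chroman-4-one
Conditions: H2 (1 atm), Pd/C, EtOAc/MeOH, rt
Reagents that add atoms: none
Why: Catalytic hydrogenolysis should cleave the four benzyl ethers under neutral conditions that leave the chelated aryl ketone, the methyl ethers and the three stereocentres untouched.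

**Compound list**
1 | (2S)-naringenin, (2S)-5,7-dihydroxy-2-(4-hydroxyphenyl)chroman-4-one | O=C1C[C@@H](c2ccc(O)cc2)Oc2cc(O)cc(O)c12 | starting material
2 | (2S)-7-(benzyloxy)-2-[4-(benzyloxy)phenyl]-5-hydroxychroman-4-one | O=C1C[C@@H](c2ccc(OCc3ccccc3)cc2)Oc2cc(OCc3ccccc3)cc(O)c12 | intermediate
3 | (2S)-7-(benzyloxy)-2-[4-(benzyloxy)phenyl]-5-hydroxy-6-iodochroman-4-one | O=C1C[C@@H](c2ccc(OCc3ccccc3)cc2)Oc2cc(OCc3ccccc3)c(I)c(O)c12 | intermediate
4 | 3-hydroxy-2,4-dimethoxybenzaldehyde | COc1ccc(C=O)c(OC)c1O | starting material
5 | 3-(benzyloxy)-2,4-dimethoxybenzaldehyde | COc1ccc(C=O)c(OC)c1OCc1ccccc1 | intermediate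
6 | (E)-2-[2-(3-benzyloxy-2,4-dimethoxyphenyl)ethenyl]-4,4,5,5-tetramethyl-1,3,2-dioxaborolane | COc1ccc(/C=C/B2OC(C)(C)C(C)(C)O2)c(OC)c1OCc1ccccc1 | intermediate
7 | 3-(benzyloxy)phenol | Oc1cccc(OCc2ccccc2)c1 | starting material
8 | [3-(benzyloxy)phenoxy]methyl pivalate | CC(C)(C)C(=O)OCOc1cccc(OCc2ccccc2)c1 | intermediate
9 | (2S)-7-(benzyloxy)-2-[4-(benzyloxy)phenyl]-6-[(E)-2-(3-benzyloxy-2,4-dimethoxyphenyl)ethenyl]-5-hydroxychroman-4-one | O=C1C[C@@H](c2ccc(OCc3ccccc3)cc2)Oc2cc(OCc3ccccc3)c(/C=C/c3ccc(OC)c(OCc4ccccc4)c3OC)c(O)c12 | intermediate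
10 | [3-(benzyloxy)phenyl](methylidene)oxonium ion, the aryloxymethyl oxocarbenium ion, paired with the chiral acid anion | C=[O+]c1cccc(OCc2ccccc2)c1 | intermediate
11 | open-chain C4 benzylic cation: cationic CH on C6 of the flavanone, joined to the (R)-configured C3 that bears the 3-benzyloxy-2,4-dimethoxyphenyl group and the CH2–O–(3-benzyloxyphenyl) arm | COc1ccc([C@@H]([CH+]c2c(OCc3ccccc3)cc3c(c2O)C(=O)C[C@@H](c2ccc(OCc4ccccc4)cc2)O3)COc2cccc(OCc3ccccc3)c2)c(OC)c1OCc1ccccc1 | intermediate
12 | (2S)-7-(benzyloxy)-2-[4-(benzyloxy)phenyl]-6-[(3R,4S)-7-(benzyloxy)-3-(3-benzyloxy-2,4-dimethoxyphenyl)chroman-4-yl]-5-hydroxychroman-4-one | COc1ccc([C@@H]2COc3cc(OCc4ccccc4)ccc3[C@H]2c2c(OCc3ccccc3)cc3c(c2O)C(=O)C[C@@H](c2ccc(OCc4ccccc4)cc2)O3)c(OC)c1OCc1ccccc1 | intermediate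
13 | (2S)-5,7-dihydroxy-6-[(3R,4S)-7-hydroxy-3-(3-hydroxy-2,4-dimethoxyphenyl)chroman-4-yl]-2-(4-hydroxyphenyl)chroman-4-one | COc1ccc([C@@H]2COc3cc(O)ccc3[C@H]2c2c(O)cc3c(c2O)C(=O)C[C@@H](c2ccc(O)cc2)O3)c(OC)c1O | target

**Count and risks**
Total step count: 8. Longest linear sequence: 5 steps (1 → 2 → 6 → 7 → 8; the aldehyde branch 3 → 4 → 6 → 7 → 8 is equally long).

Step 7 (carries the label "Proposed new method:"). What may go wrong: weak enantiofacial discrimination by the chiral anion, addition with the opposite regiochemistry, Friedel–Crafts aryloxymethylation of the electron-rich rings, or acid-catalysed closure of O5 onto the alkene. The fallback uses known chemistry and sets out from 8 and 9. The oxa-Povarov reaction would be run in its known achiral Lewis-acid-promoted form (SnCl4, CH2Cl2, −78 °C), giving up catalyst control. This should give the two trans adducts, 12 and (2S)-7-(benzyloxy)-2-[4-(benzyloxy)phenyl]-6-[(3S,4R)-7-(benzyloxy)-3-(3-benzyloxy-2,4-dimethoxyphenyl)chroman-4-yl]-5-hydroxychroman-4-one F1. Because the (2S) centre of the flavanone is already in place, these are diastereomers and would be separated by chromatography (preparative HPLC if needed). The route comes back at 12.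

Step 6. What may go wrong: opening of the flavanone ring to the chalcone phenoxide in the basic aqueous medium, with loss of the C2 configuration, and protodeboronation or hydrodeiodination at the hindered site. The fallback replaces the boron partner by a tin partner so that the coupling needs no base. It sets out from 5, which a Takai-type olefination (Bu3SnCHBr2, CrCl2, LiI, THF/DMF) should convert into (E)-tributyl[2-(3-benzyloxy-2,4-dimethoxyphenyl)ethenyl]stannane F2. A Stille coupling of F2 with 3 (Pd(PPh3)4, CuI, DMF, 50 °C) comes back to the route at 9.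

Step 2. What may go wrong: iodination at C8 (para to the 5-OH) or double iodination competing with attack at C6. In the fallback the regiochemistry is no longer left to the innate preference of the free arene. Starting from 2, O5 is first converted into its thallium phenoxide (TlOAc, CH2Cl2) and iodine (I2) is then delivered to the adjacent C6, a method established for 5-hydroxy-7-alkoxyflavones. It comes back at 3 and makes no new compound (F0).

**Further compounds**
F1 | step 7 | (2S)-7-(benzyloxy)-2-[4-(benzyloxy)phenyl]-6-[(3S,4R)-7-(benzyloxy)-3-(3-benzyloxy-2,4-dimethoxyphenyl)chroman-4-yl]-5-hydroxychroman-4-one | COc1ccc([C@H]2COc3cc(OCc4ccccc4)ccc3[C@@H]2c2c(OCc3ccccc3)cc3c(c2O)C(=O)C[C@@H](c2ccc(OCc4ccccc4)cc2)O3)c(OC)c1OCc1ccccc1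
F2 | step 6 | (E)-tributyl[2-(3-benzyloxy-2,4-dimethoxyphenyl)ethenyl]stannane | CCCC[Sn](CCCC)(CCCC)/C=C/c1ccc(OC)c(OCc2ccccc2)c1OC
F0 | step 2 | none | none
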